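In this stirred vessel of constant volume, four flasks differ in their charge of second catalyst, which enters in portions, so that charge is the one concentration whose order has to be read.

| flask | substrate | coupling partner | free catalyst | second catalyst | remark | time |
|---|---|---|---|---|---|---|
| zeta | 0.095 M | 1.5 equiv | 0.088 mol% | 0.027 mol% (in portions, 4) | run made earlier; portions every 4.0 s |  |
| epsilon | 0.095 M | 1.5 equiv | 0.088 mol% | 0.27 mol% (in portions, 4) | run made earlier; portions every 4.0 s |  |
| red | 0.095 M | 1.50 equiv | 0.088 mol% | 0.05 mol% (in portions, 4) | the portions of second catalyst follow each other after 4.0 s, the first at the start | 2.0 min |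
| violet | 0.095 M | 1.50 equiv | 0.088 mol% | 0.1 mol% (in portions, 4) | the portions of second catalyst follow each other after 4.0 s, the first at the start | 2.0 min |
| green | 0.095 M | 1.50 equiv | 0.088 mol% | 0.2 mol% (in portions, 4) | the portions of second catalyst follow each other after 4.0 s, the first at the start | 2.0 min |
| blue | 0.095 M | 1.50 equiv | 0.088 mol% | 0.4 mol% (in portions, 4) | the portions of second catalyst follow each other after 4.0 s, the first at the start | 2.0 min |

- zeta (time / s: target / %): 10.0: 0; 20.0: 0; 40.0: 0.4; 60.0: 0.5; 80.0: 1.4
- epsilon (time / s: target / %): 10.0: 0.1; 12.0: 0; 25.0: 0.8; 40.0: 3.2; 80.0: 8.1

(scatter of a reading: 0.5 percentage points)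

- target is meant together with its idle complex
- on the list of suspects stand: substrate + free catalyst <-> free catalyst + open intermediate; second catalyst + open intermediate <-> catalyst intermediate; coupling partner + catalyst intermediate -> second catalyst + target; coupling partner + target -> over-reaction product; second catalyst + target <-> idle complex
- "hardly changes" means that all values lie within two and a half points (for a concentration: within two and a half percent of the largest)

- amount of target at the end, in percent of the substrate charged for red, violet, green, blue, in this order
- how that number moves from the first to the last of them (hardly changes / falls all the way / rises, then falls / falls, then rises / rises all the way)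

Zeta and epsilon share their charges of substrate, coupling partner and free catalyst, and differ in second catalyst, 0.027 mol% against 0.27 mol%, ten times as much. Two amounts therefore carry the comparison: target at 80.0 s, which is 1.4% in zeta and 8.1% in epsilon. The earlier zeta readings, 0.4% and 0.5%, lie too near the scatter of 0.5 percentage points to serve, and even the later one is a rough reading. The logarithm of the ratio of these two amounts, divided by the logarithm of the ratio of the loadings, is the apparent order in second catalyst, here read as 0.762; as a reading it carries the scatter of both amounts, and so read it stands below first order and above zero.

My own reckoning extends epsilon's last slope, from 40.0 s to 80.0 s, up to 2.0 min, which gives 13.0% of target at the epsilon loading. Scaled with the order, this puts red at 3.59% and blue at 17.5%.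

The forecast gives 3.8%, 6.5%, 10% and 13%, and says rises all the way, on the ground that “Ten times the catalyst therefore gives only about 5.5 times the rate, so the response is saturating.” It shares my direction but stands lower than my reckoning at blue.

The flasks give 3.90%, 7.06%, 11.7% and 17.3% of target for red, violet, green and blue: rises all the way.

    substrate + free catalyst ⇌ free catalyst + open intermediate (K = 1.10, k = 42.0 M⁻¹ s⁻¹)
    second catalyst + open intermediate ⇌ catalyst intermediate (K = 10.0 M⁻¹, k = 89.0 M⁻¹ s⁻¹)
    coupling partner + catalyst intermediate → second catalyst + target (k = 120 M⁻¹ s⁻¹)
    coupling partner + target → over-reaction product (k = 0.0270 M⁻¹ s⁻¹)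
    second catalyst + target ⇌ idle complex (K = 8.80 M⁻¹, k = 0.270 M⁻¹ s⁻¹)

Open intermediate at the end stands at 24.9% in red and 11.1% in blue. Starting from red's result, the order 0.762 puts blue at 19.0%, against the 17.3% it holds. Read from the results themselves, the order is 0.716 from red to blue and 0.564 from green to blue.

Readings and results are calculated for substances that don't exist; scatter was added.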